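**Assumption:** the target SMILES has no stereodescriptor and the molecule has no stereogenic element (no stereocentre, and the diaryl ether bonds rotate freely with only three ortho substituents). It is therefore made as the single achiral compound drawn, and no enantiocontrol is needed.

## Analysis of the target

The target is 3,4,5-tribromo-2-(3,5-dibromo-2-methoxyphenoxy)phenol: two benzene rings joined by one ether oxygen, with no further ring, chain or stereocentre. Ring B is the phenol ring (C1 OH, C2 O-aryl, C3/C4/C5 Br, C6 H). Ring A is the anisole ring (C1′ ether O, C2′ OMe, C3′ and C5′ Br, C4′ and C6′ H). Both rings are catechol-type, and the two oxygen functions next to the ether carbons differ only by one methyl group, so they must be told apart. The ether oxygen is tri-ortho-substituted (OH and Br on ring B, OMe on ring A) and sits on the more hindered oxygen position of ring B. The ring B bromine pattern is not what bromination of the free phenol would give, because C6–H ortho to the OH would react first; the ring B bromines must therefore be set under a different director. Five C–Br bonds rule out Pd, Ni, hot low-valent Cu, organolithium reagents and hydrogenolysis on late intermediates. The feature that invites the key move is the C1(OH)–C2(O-aryl) pair of ring B: it is the retron of an O–H insertion by a 2-oxocyclohexadienylidene, with C1 as the carbonyl carbon and C2 as the carbene carbon. In that reading ring B becomes the electrophile at its most hindered carbon, and its free OH appears without any protecting group.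

## Retrosynthetic reasoning

**10 to 8 and 4.** The C2–O bond of ring B is cut and the ether oxygen stays on ring A. Cutting O–C1′ instead would make ring B the nucleophile at its most hindered, least nucleophilic oxygen and would force a protecting group onto the C1 hydroxyl. With the chosen cut, ring B is a dearomatised quinone diazide 8 whose diazo carbon becomes C2 and whose carbonyl becomes the C1 hydroxyl, and ring A is the phenol 4 that already carries its methyl group. The forward reaction has to generate the metal carbene 9 from 8 without touching five C–Br bonds and insert it into the O–H bond of 4. It forms the ether bond, aromatises ring B and releases the free phenol in the same operation, so that the last step gives 10 directly.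

**8 to 7.** The C=N2 unit is traced back to the C–NH2 of an ortho-aminophenol. The forward step is a diazotisation in which the diazonium phenol loses its proton to give the neutral diazo oxide.

**7 to 6 to 5.** The O–CH3 bond of 6 is cut last, then the two C–Br bonds at C3 and C5 of ring B. These two carbons are ortho and para to the nitrogen that stands on C2, so a free amine can direct both bromines, while the bromine at C4 (para to oxygen) is already present in 5. The nitrogen thus does two jobs: it sets the bromine pattern that the final OH could not set, and it becomes the leaving group of the key step. The methyl ether keeps the oxygen a weak director during bromination.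

**4 to 1.** The C1′–O bond of ring A is cut back to a C–Br bond. In 1 the two bromines ortho to the methoxy group are equivalent, so one bromine–magnesium exchange at that position (2), borylation (3) and oxidation give 4 in one flask with the two remaining bromines ortho and para to OMe, as ring A requires.

## Alternatives that were turned down

**Alternative 1:** the textbook disconnection, O–C1′, by O-arylation of a ring B phenol. A copper(II)-mediated Chan–Lam–Evans coupling of boronic acid A1 with phenol A2 (ring B with its second oxygen carried as an isopropyl ether, bromines in place) would give the protected ether A3, and Lewis-acid cleavage of the isopropyl ether would give 10. It was turned down for three reasons. A2 is a 2,6-disubstituted, threefold brominated phenoxide, a poor partner for transmetalation and for reductive elimination to a tri-ortho-substituted ether. An Ullmann variant would put copper(I) in front of five C–Br bonds. And the route spends two of its four steps on placing and removing a group whose only task is to distinguish two oxygens. It is kept as the basis of the fallback.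

**Alternative 2:** the biomimetic disconnection, C2–O of ring B by oxidative phenol coupling. Anodic or one-electron chemical oxidation of a mixture of 4 and phenol A4 would join the oxygen of 4 to an ortho carbon of A4, via dienone A5 (formed as a racemate), which tautomerises to 10. This is two steps in all and very attractive. It was turned down because nothing in the two substrates decides the outcome. 4 is the more easily oxidised partner, and its radical or cation is captured at the methoxy-bearing carbon or couples through carbon. A4 can couple through oxygen, the ortho carbon or the brominated para carbon. Homo-coupling competes statistically with cross-coupling. In the organism an enzyme pocket makes these choices; in a flask a mixture of C–O and C–C dimers is expected.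

**Alternative 3:** late bromination of ring A. SNAr of the phenoxide of A2 on aldehyde A6 would give ether A7, Dakin oxidation would give phenol A8, bromination ortho and para to the new hydroxyl would give A9, O-methylation would give A3, and deprotection would give 10. The idea of letting a free phenol direct the ring A bromines is sound. It was turned down because the same logic fails on ring B (C6–H would be brominated first), so ring B still needs pre-bromination and a protecting group. The SNAr must also push a hindered, deactivated phenoxide onto a weakly activated fluoroarene. The sequence is six linear steps.

Key step: step 5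

## Route

**Step 1**
Reactants: 1 2,4,6-tribromoanisole
Product: 4 3,5-dibromo-2-methoxyphenol, via arylmagnesium chloride 2 (not isolated), via dimethyl arylboronate 3 (not isolated)
Conditions: i-PrMgCl·LiCl (1.05 equiv), THF, −15 °C; B(OMe)3, −15 °C → rt; then 30% aq. H2O2, 0 °C → rt
Reagents that add atoms: hydrogen peroxide, OO
Why: Br/Mg exchange with the turbo-Grignard reagent should occur at a bromine ortho to the methoxy group (inductive activation and chelation; the two ortho bromines are equivalent), and the arylmagnesium 2 is borylated to 3, which undergoes oxidative 1,2-migration from boron to oxygen to give the phenol. Both remaining bromines are meta to the C–Mg bond, so no aryne can form.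

**Step 2**
Reactants: 5 5-bromo-2-methoxyaniline
Product: 6 2,3,4-tribromo-6-methoxyaniline
Conditions: NBS (2.05 equiv), MeCN, 0 °C → rt, dark
Reagents that add atoms: N-bromosuccinimide, O=C1CCC(=O)N1Br
Why: Electrophilic aromatic bromination directed by the free amino group, the strongest donor on the ring: its para position and its open ortho position are brominated. The remaining C–H is only ortho to the weaker methoxy donor and meta to the amine, and should stay untouched with two equivalents.

**Step 3**
Reactants: 6 2,3,4-tribromo-6-methoxyaniline
Product: 7 2-amino-3,4,5-tribromophenol
Conditions: BBr3 (3 equiv), CH2Cl2, −78 °C → rt; MeOH, then aq. NaHCO3, under Ar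
Reagents that add atoms: none
Why: Lewis-acid cleavage of an aryl methyl ether: one equivalent of BBr3 is tied up by the amine, and the excess activates the ether oxygen so that bromide attacks the methyl group. C–Br and C–N bonds are inert, and the product is kept under argon and used at once.

**Step 4**
Reactants: 7 2-amino-3,4,5-tribromophenol
Product: 8 3,4,5-tribromo-6-diazocyclohexa-2,4-dien-1-one
Conditions: t-BuONO (1.3 equiv), AcOH (1 equiv), THF, 0 °C, dark
Reagents that add atoms: tert-butyl nitrite, CC(C)(C)ON=O
Why: Diazotisation of an ortho-aminophenol: the diazonium ion loses the acidic phenolic proton and is obtained as the neutral quinone diazide (diazo oxide), a class that halogen substituents stabilise. Low temperature and exclusion of light prevent loss of nitrogen.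

**Step 5**
Reactants: 8 3,4,5-tribromo-6-diazocyclohexa-2,4-dien-1-one; 4 3,5-dibromo-2-methoxyphenol
Product: 10 3,4,5-tribromo-2-(3,5-dibromo-2-methoxyphenoxy)phenol, via rhodium quinoid carbene 9 (not isolated)
Conditions: Rh2(OAc)4 (2 mol%), 4 (2 equiv), ClCH2CH2Cl, 60 °C, slow addition of 8 over 3 h, dark
Reagents that add atoms: none
Why: Rh2(OAc)4 attacks the diazo carbon C6 of 8, N2 leaves, and the electrophilic rhodium quinoid carbene 9 results. The hydroxyl oxygen of 4 adds to the carbene carbon to give a rhodium-associated oxonium ylide, and proton transfer from the oxonium oxygen to the dienone oxygen releases the catalyst and aromatises ring B, so that C6 of 8 becomes C2 (O-aryl) and the carbonyl carbon becomes C1 (OH) of 10. The closest known reaction types are the Rh(II)-catalysed O–H insertion of quinone diazides and diazonaphthoquinones into alcohols, water and carboxylic acids, which gives ortho-oxygenated aryl ethers, and the O–H insertion of rhodium carbenes into phenols. No ring is closed and no stereocentre is formed. The regiochemistry cannot vary, because the carbene carbon is fixed between the carbonyl carbon and C5–Br of 8; the ether oxygen therefore arrives at the hindered position that a nucleophilic arylation reaches only with difficulty. The step needs O- over C-selectivity at 4: two bromines deactivate its ring carbons, and its only free positions are C4 (between two bromines) and C6, so the O–H bond should be the most nucleophilic site. It also needs carbene capture to outrun Wolff ring contraction, dimerisation and a second insertion into the phenol of 10: metal catalysis at 60 °C in the dark disfavours the Wolff pathway, slow addition keeps the concentration of 8 low, and the excess of 4 competes against 10. The five C–Br bonds should be inert, since no low-valent metal is present and bromonium ylide formation is reversible.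

## Compound list

1 | 2,4,6-tribromoanisole (1,3,5-tribromo-2-methoxybenzene) | COc1c(Br)cc(Br)cc1Br | starting material
2 | (3,5-dibromo-2-methoxyphenyl)magnesium chloride | COc1c([Mg]Cl)cc(Br)cc1Br | intermediate (not isolated)
3 | dimethyl (3,5-dibromo-2-methoxyphenyl)boronate | COB(OC)c1cc(Br)cc(Br)c1OC | intermediate (not isolated)
4 | 3,5-dibromo-2-methoxyphenol | COc1c(O)cc(Br)cc1Br | intermediate
5 | 5-bromo-2-methoxyaniline | COc1ccc(Br)cc1N | starting material
6 | 2,3,4-tribromo-6-methoxyaniline | COc1cc(Br)c(Br)c(Br)c1N | intermediate
7 | 2-amino-3,4,5-tribromophenol | Nc1c(O)cc(Br)c(Br)c1Br | intermediate
8 | 3,4,5-tribromo-6-diazocyclohexa-2,4-dien-1-one | O=C1C=C(Br)C(Br)=C(Br)C1=[N+]=[N-] | intermediate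
9 | rhodium carbene of 3,4,5-tribromo-6-oxocyclohexa-2,4-dien-1-ylidene (Rh2(OAc)4 ligand sphere not drawn) | O=C1C=C(Br)C(Br)=C(Br)C1=[Rh] | intermediate (not isolated)
10 | 3,4,5-tribromo-2-(3,5-dibromo-2-methoxyphenoxy)phenol | COc1c(Br)cc(Br)cc1Oc1c(O)cc(Br)c(Br)c1Br | target

## Step count and risk

Total step count: 5. Longest linear sequence: 4 (steps 2, 3, 4, 5). The route is convergent; step 1 supplies the second fragment.

**Step 5 (key step).** The carbene may attack a ring carbon of 4 instead of its oxygen, the diazo compound may contract by the Wolff pathway and be trapped by 4 as an ester, or the carbene may insert a second time into the phenol of the product. Steric shielding of the diazo carbon by the neighbouring bromine may also slow carbene formation enough for dimerisation to compete. The fallback gives up the carbene logic and forms the other C–O bond with a hypervalent iodine electrophile; it sets out from 1 and comes back at 10.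
- 1 is taken to 2 as in step 1, quenched with B(OMe)3 and hydrolysed with aqueous acid without oxidation, to give (3,5-dibromo-2-methoxyphenyl)boronic acid F1.
- F1 is treated with iodomesitylene, mCPBA and BF3·OEt2 in CH2Cl2 to give (3,5-dibromo-2-methoxyphenyl)(2,4,6-trimethylphenyl)iodonium tetrafluoroborate F2.
- Commercial 2-(propan-2-yloxy)phenol F3 is tribrominated (Br2, NaOAc, AcOH) para and ortho to the free hydroxyl and para to the ether oxygen, to give 2,3,4-tribromo-6-(propan-2-yloxy)phenol F4.
- The potassium salt of F4 (t-BuOK, THF) is arylated by F2 without metal; the electron-poor dibromomethoxyphenyl group should be transferred in preference to mesityl, to give 1,2,3-tribromo-4-(3,5-dibromo-2-methoxyphenoxy)-5-(propan-2-yloxy)benzene F5.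
- BCl3 in CH2Cl2 cleaves the isopropyl ether selectively in the presence of the methyl ether and gives 10.

**Step 4.** Nitrosation of the weakly basic, hindered amine may be slow; the diazo oxide may couple with unreacted aminophenol or lose nitrogen on exposure to light or on concentration. It is also a potentially explosive solid and should be handled in solution on small scale. If 8 cannot be obtained in usable form, the diazo route is left altogether and the iodonium sequence described for step 5 is used. That fallback sets out from 1, comes back at 10, needs neither 7 nor 8, and makes no compound beyond F1 to F5.

**Step 3.** Ether cleavage may stall because the amine binds the Lewis acid, and the aminophenol may oxidise in air during work-up. The fallback builds 7 without any ether cleavage; it replaces 5 and 6 and comes back at 7. Commercial 3,4,5-tribromophenol F6 is nitrated (dilute HNO3, AcOH/CH2Cl2, 0 °C) at one of its two equivalent ortho positions, the para position being blocked, to give 3,4,5-tribromo-2-nitrophenol F7. F7 is reduced with Na2S2O4 in THF/water, or with SnCl2 in EtOH, which leaves the C–Br bonds intact, to give 7.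

**Step 1.** Exchange may occur in part at the para bromine or twice, the Grignard reagent may be protonated before borylation, or oxidation of the boronate may be incomplete. The fallback builds the phenol oxygen by aryl migration instead of metalation; it replaces 1 and comes back at 4. Commercial 3,5-dibromo-2-hydroxybenzaldehyde F8 is O-methylated (MeI, K2CO3, DMF) to 3,5-dibromo-2-methoxybenzaldehyde F9. Baeyer–Villiger oxidation with mCPBA in CH2Cl2 gives 3,5-dibromo-2-methoxyphenyl formate F10, and methanolysis (K2CO3 cat., MeOH) gives 4.

## Further compounds

F1 | step 5 | (3,5-dibromo-2-methoxyphenyl)boronic acid | COc1c(B(O)O)cc(Br)cc1Br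
F2 | step 5 | (3,5-dibromo-2-methoxyphenyl)(2,4,6-trimethylphenyl)iodonium tetrafluoroborate | COc1c([I+]c2c(C)cc(C)cc2C)cc(Br)cc1Br.F[B-](F)(F)F
F3 | step 5 | 2-(propan-2-yloxy)phenol | CC(C)Oc1ccccc1O
F4 | step 5 | 2,3,4-tribromo-6-(propan-2-yloxy)phenol | CC(C)Oc1cc(Br)c(Br)c(Br)c1O
F5 | step 5 | 1,2,3-tribromo-4-(3,5-dibromo-2-methoxyphenoxy)-5-(propan-2-yloxy)benzene | COc1c(Br)cc(Br)cc1Oc1c(OC(C)C)cc(Br)c(Br)c1Br
F0 | step 4 | none | none
F6 | step 3 | 3,4,5-tribromophenol | Oc1cc(Br)c(Br)c(Br)c1
F7 | step 3 | 3,4,5-tribromo-2-nitrophenol | Oc1cc(Br)c(Br)c(Br)c1[N+](=O)[O-]
F8 | step 1 | 3,5-dibromo-2-hydroxybenzaldehyde | O=Cc1cc(Br)cc(Br)c1O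
F9 | step 1 | 3,5-dibromo-2-methoxybenzaldehyde | COc1c(C=O)cc(Br)cc1Br
F10 | step 1 | 3,5-dibromo-2-methoxyphenyl formate | COc1c(OC=O)cc(Br)cc1Br
A1 | alternative 1 | (3,5-dibromo-2-methoxyphenyl)boronic acid | COc1c(B(O)O)cc(Br)cc1Br
A2 | alternative 1 | 2,3,4-tribromo-6-(propan-2-yloxy)phenol | CC(C)Oc1cc(Br)c(Br)c(Br)c1O
A3 | alternative 1 | 1,2,3-tribromo-4-(3,5-dibromo-2-methoxyphenoxy)-5-(propan-2-yloxy)benzene | COc1c(Br)cc(Br)cc1Oc1c(OC(C)C)cc(Br)c(Br)c1Br
A4 | alternative 2 | 3,4,5-tribromophenol | Oc1cc(Br)c(Br)c(Br)c1
A5 | alternative 2 | 3,4,5-tribromo-6-(3,5-dibromo-2-methoxyphenoxy)cyclohexa-2,4-dien-1-one (racemic) | COc1c(Br)cc(Br)cc1OC1C(=O)C=C(Br)C(Br)=C1Br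
A6 | alternative 3 | 2-fluorobenzaldehyde | O=Cc1ccccc1F
A7 | alternative 3 | 2-[2,3,4-tribromo-6-(propan-2-yloxy)phenoxy]benzaldehyde | CC(C)Oc1cc(Br)c(Br)c(Br)c1Oc1ccccc1C=O
A8 | alternative 3 | 2-[2,3,4-tribromo-6-(propan-2-yloxy)phenoxy]phenol | CC(C)Oc1cc(Br)c(Br)c(Br)c1Oc1ccccc1O
A9 | alternative 3 | 2,4-dibromo-6-[2,3,4-tribromo-6-(propan-2-yloxy)phenoxy]phenol | CC(C)Oc1cc(Br)c(Br)c(Br)c1Oc1cc(Br)cc(Br)c1O
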